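**Strategy.** The dihydropyran (ring C) shares the C4a–C8a edge with ring A: C4a carries the C4 methylene, C8a carries O1, and the lone stereocenter C2 is an O-bearing benzylic carbon, i.e. a ring-opened 2-phenyloxetane. The route therefore cuts C4–C4a and O1–C8a together. One palladium/norbornene (Catellani) annulation should move palladium from the C8a iodide to C4a–H, open (S)-2-phenyloxetane at its CH2–O bond and close the aryl ether at C8a, leaving C2 untouched. The precursor is methyl 2-(benzyloxy)-6-iodo-4-methoxybenzoate, whose ortho ester blocks the second ortho site and later becomes C2' of the benzofuran (intramolecular Wittig), before global debenzylation.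

Key step: step 5

Remark 1 (structure): ring D carries three ring oxygens (O1', the C4' methoxyl, the C6' hydroxyl) with the methyl at C5' between the last two, so its building block must be a 2,4,6-trioxygenated 3-methylbenzaldehyde; a 2,4-dihydroxy-3-methylbenzaldehyde lacks the oxygen that becomes O1' and cannot give the target.

Remark 2 (assumption): methyl 2-amino-4,6-dimethoxybenzoate and 2,4,6-trihydroxy-3-methylbenzaldehyde are taken as purchasable; the latter is otherwise one Vilsmeier–Haack formylation from 2-methylphloroglucinol.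

**Route**

Step 1
Reactants: 1 methyl 2-amino-4,6-dimethoxybenzoate
Product: 2 methyl 2-iodo-4,6-dimethoxybenzoate
Conditions: NaNO2, 2 M HCl, MeCN, 0 °C; then KI, 0 °C to rt
Reagents that add atoms: potassium iodide, [K+].[I-]
Why: Sandmeyer-type iododediazoniation puts iodine exactly where the amino group was (ortho to the ester), which electrophilic iodination of this electron-rich ring, prone to attack at C3 or C5, could not guarantee.

Step 2
Reactants: 2 methyl 2-iodo-4,6-dimethoxybenzoate
Product: 3 methyl 2-hydroxy-6-iodo-4-methoxybenzoate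
Conditions: BCl3 (1.5 equiv), CH2Cl2, −78 to 0 °C; aqueous work-up
Reagents that add atoms: none
Why: Chelation-controlled Lewis-acid demethylation, in which BCl3 bound to the ester carbonyl should cleave only the ortho methoxyl through a six-membered chelate and leave the para methoxyl, the ester and the aryl iodide alone.

Step 3
Reactants: 3 methyl 2-hydroxy-6-iodo-4-methoxybenzoate
Product: 4 methyl 2-(benzyloxy)-6-iodo-4-methoxybenzoate
Conditions: BnBr, K2CO3, DMF, rt to 50 °C
Reagents that add atoms: benzyl bromide, BrCc1ccccc1
Why: Williamson etherification of the salicylate phenol; the hindered ester and the aryl iodide are inert to K2CO3 and BnBr.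

Step 4
Reactants: 5 (S)-3-chloro-1-phenylpropan-1-ol
Product: 6 (S)-2-phenyloxetane
Conditions: KOtBu, THF, 0 °C to reflux
Reagents that add atoms: none
Why: Intramolecular Williamson etherification (4-exo-tet) at the primary chloride; the carbinol carbon is not a reacting centre, so the (S) configuration is carried over unchanged.

Step 5
Reactants: 4 methyl 2-(benzyloxy)-6-iodo-4-methoxybenzoate; 6 (S)-2-phenyloxetane (3 equiv)
Product: 7 methyl (S)-7-(benzyloxy)-5-methoxy-2-phenylchroman-8-carboxylate
Conditions: Pd(OAc)2 (10 mol %), RuPhos (20 mol %), norbornene (50 mol %), K2CO3 (2.5 equiv), DMF, 110 °C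
Reagents that add atoms: none
Why: Proposed new method: zerovalent palladium inserts into the C8a–I bond, norbornene inserts and relays divalent palladium to C4a–H (carbonate-assisted metalation) to give the aryl–norbornyl palladacycle, which should open the strained oxetane (or its iodide-opened 3-iodoalkoxide) by SN2 attack at the CH2–O carbon to give tetravalent palladium; aryl–alkyl reductive elimination then forms C4–C4a, norbornene is expelled by β-carbon elimination because both ortho positions are now substituted, and the tethered alkoxide replaces iodide on divalent palladium. The closest known reaction types are the Catellani annulation of aryl iodides with epoxides to 2,3-dihydrobenzofurans and Catellani ortho-alkylation with primary alkyl halides, the four-membered ether here taking the role of the epoxide. Ring C closes by C–O reductive elimination (O1–C8a) from a seven-membered aryl(alkoxo)palladium chelate, helped by the bulky electron-rich biarylphosphine and the electron-withdrawing ortho ester. No stereocenter is created: C2 comes from 6 and stays (S) because only the primary C–O bond is broken and the new bond is made at oxygen. The step needs primary-over-benzylic ring opening (secured by the SN2 character under Lewis-acid-free carbonate conditions), a single C–H site (C4a–H is the only hydrogen ortho to iodine, the other ortho position carrying the ester), and C–O reductive elimination faster than β-hydride elimination of the secondary alkoxide (favoured by RuPhos).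

Step 6
Reactants: 7 methyl (S)-7-(benzyloxy)-5-methoxy-2-phenylchroman-8-carboxylate
Product: 8 (S)-7-(benzyloxy)-5-methoxy-2-phenylchroman-8-carboxylic acid
Conditions: LiI (6 equiv), pyridine, reflux; then 1 M HCl
Reagents that add atoms: none
Why: SN2 dealkylation of the methyl ester by iodide, the standard answer to a di-ortho-substituted benzoate that resists acyl-oxygen hydrolysis; aryl methyl and benzyl ethers and the C2–O1 bond should not be attacked under these conditions.

Step 7
Reactants: 9 2,4,6-trihydroxy-3-methylbenzaldehyde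
Product: 10 4,6-bis(benzyloxy)-2-hydroxy-3-methylbenzaldehyde
Conditions: BnBr (2.05 equiv), K2CO3, acetone, reflux
Reagents that add atoms: benzyl bromide, BrCc1ccccc1
Why: Regioselective Williamson etherification: the para hydroxyl (most acidic) and the unhindered ortho hydroxyl should react, while the hydroxyl wedged between formyl and methyl is held in the strongest hydrogen bond and should stay free.

Step 8
Reactants: 10 4,6-bis(benzyloxy)-2-hydroxy-3-methylbenzaldehyde
Product: 11 4,6-bis(benzyloxy)-2-methoxy-3-methylbenzaldehyde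
Conditions: MeI, K2CO3, DMF, 50 °C
Reagents that add atoms: iodomethane, CI
Why: Williamson methylation of the remaining hindered, hydrogen-bonded phenol under standard forcing conditions; this oxygen becomes the C4' methoxyl.

Step 9
Reactants: 11 4,6-bis(benzyloxy)-2-methoxy-3-methylbenzaldehyde
Product: 12 4-(benzyloxy)-6-hydroxy-2-methoxy-3-methylbenzaldehyde
Conditions: MgBr2·OEt2 (3 equiv), toluene/Et2O, 80 °C; then 1 M HCl
Reagents that add atoms: none
Why: Chelation-controlled debenzylation: MgBr2 bridges the formyl oxygen and the ortho benzyloxy oxygen and bromide should remove only that benzyl group, since the para benzyl ether cannot chelate and the ortho methyl ether cleaves far more slowly.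

Step 10
Reactants: 12 4-(benzyloxy)-6-hydroxy-2-methoxy-3-methylbenzaldehyde
Product: 13 5-(benzyloxy)-2-(hydroxymethyl)-3-methoxy-4-methylphenol
Conditions: NaBH4, THF/MeOH, 0 °C; aqueous work-up, used crude
Reagents that add atoms: none
Why: Borohydride reduction of the aldehyde to the 2-hydroxybenzyl alcohol; the ethers are inert.

Step 11
Reactants: 13 5-(benzyloxy)-2-(hydroxymethyl)-3-methoxy-4-methylphenol
Product: 14 [4-(benzyloxy)-2-hydroxy-6-methoxy-5-methylbenzyl]triphenylphosphonium bromide
Conditions: PPh3·HBr, MeCN, rt to reflux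
Reagents that add atoms: triphenylphosphonium bromide (PPh3·HBr), [PH+](c1ccccc1)(c1ccccc1)c1ccccc1.[Br-]
Why: Acid-promoted substitution of the electron-rich 2-hydroxybenzyl alcohol by PPh3 via the ortho-quinone methide (benzyl cation), the usual entry to 2-hydroxybenzylphosphonium salts.

Step 12
Reactants: 8 (S)-7-(benzyloxy)-5-methoxy-2-phenylchroman-8-carboxylic acid; 14 [4-(benzyloxy)-2-hydroxy-6-methoxy-5-methylbenzyl]triphenylphosphonium bromide
Product: 17 (S)-7-(benzyloxy)-8-[6-(benzyloxy)-4-methoxy-5-methylbenzofuran-2-yl]-5-methoxy-2-phenylchroman, via the acid chloride 15 (not isolated), via the aryl ester phosphonium salt 16 (not isolated)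
Conditions: (COCl)2, cat. DMF, CH2Cl2, 0 °C to rt, evaporate; then 14, Et3N (4 equiv), toluene, rt to reflux
Reagents that add atoms: oxalyl chloride, ClC(=O)C(=O)Cl (supplies only the chlorine of intermediate 15; no atom of it remains in 17)
Why: Acid chloride formation, O-acylation of the phenol of 14, ylide formation and intramolecular Wittig olefination of the ester carbonyl (C2'=C3') should build the furan ring in one pot, with the ester carbon of ring A becoming C2'; C2 is not involved.

Step 13
Reactants: 17 (S)-7-(benzyloxy)-8-[6-(benzyloxy)-4-methoxy-5-methylbenzofuran-2-yl]-5-methoxy-2-phenylchroman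
Product: 18 (S)-8-(6-hydroxy-4-methoxy-5-methylbenzofuran-2-yl)-5-methoxy-2-phenylchroman-7-ol
Conditions: H2 (1 atm), 10% Pd/C, EtOAc/MeOH, rt, stopped after uptake for two benzyl groups
Reagents that add atoms: none
Why: Catalytic hydrogenolysis of both aryl benzyl ethers under neutral conditions; the cyclic benzylic C2–O1 bond and the benzofuran C2'=C3' bond react much more slowly, so C2 should stay (S).

**Compound list**

1 | methyl 2-amino-4,6-dimethoxybenzoate | COC(=O)c1c(N)cc(OC)cc1OC | starting material
2 | methyl 2-iodo-4,6-dimethoxybenzoate | COC(=O)c1c(I)cc(OC)cc1OC | intermediate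
3 | methyl 2-hydroxy-6-iodo-4-methoxybenzoate | COC(=O)c1c(I)cc(OC)cc1O | intermediate
4 | methyl 2-(benzyloxy)-6-iodo-4-methoxybenzoate | COC(=O)c1c(I)cc(OC)cc1OCc1ccccc1 | intermediate
5 | (S)-3-chloro-1-phenylpropan-1-ol | ClCC[C@@H](c1ccccc1)O | starting material
6 | (S)-2-phenyloxetane | C1C[C@@H](c2ccccc2)O1 | intermediate
7 | methyl (S)-7-(benzyloxy)-5-methoxy-2-phenylchroman-8-carboxylate | COc1cc(OCc2ccccc2)c(C(=O)OC)c2c1CC[C@@H](c1ccccc1)O2 | intermediate
8 | (S)-7-(benzyloxy)-5-methoxy-2-phenylchroman-8-carboxylic acid | COc1cc(OCc2ccccc2)c(C(=O)O)c2c1CC[C@@H](c1ccccc1)O2 | intermediate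
9 | 2,4,6-trihydroxy-3-methylbenzaldehyde | Cc1c(O)cc(O)c(C=O)c1O | starting material
10 | 4,6-bis(benzyloxy)-2-hydroxy-3-methylbenzaldehyde | Cc1c(OCc2ccccc2)cc(OCc2ccccc2)c(C=O)c1O | intermediate
11 | 4,6-bis(benzyloxy)-2-methoxy-3-methylbenzaldehyde | COc1c(C)c(OCc2ccccc2)cc(OCc2ccccc2)c1C=O | intermediate
12 | 4-(benzyloxy)-6-hydroxy-2-methoxy-3-methylbenzaldehyde | COc1c(C)c(OCc2ccccc2)cc(O)c1C=O | intermediate
13 | 5-(benzyloxy)-2-(hydroxymethyl)-3-methoxy-4-methylphenol | COc1c(C)c(OCc2ccccc2)cc(O)c1CO | intermediate
14 | [4-(benzyloxy)-2-hydroxy-6-methoxy-5-methylbenzyl]triphenylphosphonium bromide | COc1c(C)c(OCc2ccccc2)cc(O)c1C[P+](c1ccccc1)(c1ccccc1)c1ccccc1.[Br-] | intermediate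
15 | (S)-7-(benzyloxy)-5-methoxy-2-phenylchroman-8-carbonyl chloride | COc1cc(OCc2ccccc2)c(C(=O)Cl)c2c1CC[C@@H](c1ccccc1)O2 | intermediate
16 | [4-(benzyloxy)-2-({[(S)-7-(benzyloxy)-5-methoxy-2-phenylchroman-8-yl]carbonyl}oxy)-6-methoxy-5-methylbenzyl]triphenylphosphonium bromide | COc1cc(OCc2ccccc2)c(C(=O)Oc3cc(OCc4ccccc4)c(C)c(OC)c3C[P+](c4ccccc4)(c4ccccc4)c4ccccc4)c2c1CC[C@@H](c1ccccc1)O2.[Br-] | intermediate
17 | (S)-7-(benzyloxy)-8-[6-(benzyloxy)-4-methoxy-5-methylbenzofuran-2-yl]-5-methoxy-2-phenylchroman | COc1cc(OCc2ccccc2)c(-c2cc3c(OC)c(C)c(OCc4ccccc4)cc3o2)c2c1CC[C@@H](c1ccccc1)O2 | intermediate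
18 | (S)-8-(6-hydroxy-4-methoxy-5-methylbenzofuran-2-yl)-5-methoxy-2-phenylchroman-7-ol | COc1cc(O)c(-c2cc3c(OC)c(C)c(O)cc3o2)c2c1CC[C@@H](c1ccccc1)O2 | target

**Count**

Total steps: 13. Longest linear sequence: 7 steps (1, 2, 3, 5, 6, 12, 13; the ring D branch 7, 8, 9, 10, 11, 12, 13 is equally long).

**Steps most likely to fail**

1. Step 5 (proposed new method). The palladacycle may open the unactivated oxetane too slowly and instead collapse onto norbornene or be protonated. C–H palladation next to the C5 methoxyl may be sluggish. The secondary palladium alkoxide may undergo β-hydride elimination instead of C–O reductive elimination.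
Fallback (known chemistry only), setting out from aryl iodide 4 and returning at 7: palladium-catalysed hydroxylation (Pd2(dba)3, tBuXPhos, KOH, dioxane/H2O; the di-ortho-substituted ester resists hydroxide) should give the phenol methyl 2-(benzyloxy)-6-hydroxy-4-methoxybenzoate F1. Magnesium-mediated ortho-formylation (MgCl2, Et3N, paraformaldehyde, MeCN) at its only free ortho carbon gives methyl 6-(benzyloxy)-3-formyl-2-hydroxy-4-methoxybenzoate F2. Wittig olefination with Ph3P=CHC(O)Ph gives the enone methyl 6-(benzyloxy)-2-hydroxy-4-methoxy-3-[(E)-3-oxo-3-phenylprop-1-en-1-yl]benzoate F3. Conjugate hydrogenation (H2, RhCl(PPh3)3), which spares the benzyl ether, gives the ketone methyl 6-(benzyloxy)-2-hydroxy-4-methoxy-3-(3-oxo-3-phenylpropyl)benzoate F4. Corey–Bakshi–Shibata reduction with the (S)-oxazaborolidine and BH3·SMe2 gives the alcohol methyl 6-(benzyloxy)-2-hydroxy-3-[(R)-3-hydroxy-3-phenylpropyl]-4-methoxybenzoate F5. Mitsunobu cyclisation (PPh3, DIAD) then closes O1–C2 with inversion and arrives at 7 with the (S) configuration.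

2. Step 12. Attack of the ylide on the carbonyl of a di-ortho-substituted aryl ester may be too slow, so that ester cleavage or C-acylation of the ylide takes over.
Fallback, setting out from ester 7 (step 6 is then not needed) and returning at 17: LiAlH4 reduction gives the alcohol [(S)-7-(benzyloxy)-5-methoxy-2-phenylchroman-8-yl]methanol F6. MnO2 oxidation gives the aldehyde (S)-7-(benzyloxy)-5-methoxy-2-phenylchroman-8-carbaldehyde F7. Intermolecular Wittig reaction with the ylide of 14 (LiHMDS, 2 equiv, THF) gives the 2-hydroxystilbene 5-(benzyloxy)-2-{(E)-2-[(S)-7-(benzyloxy)-5-methoxy-2-phenylchroman-8-yl]ethenyl}-3-methoxy-4-methylphenol F8; the alkene geometry does not matter. Oxidative cyclisation of the phenol onto the alkene (I2, K2CO3, THF, or PhI(OAc)2, MeCN) forms O1'–C2' and gives 17.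

3. Step 7. Site selection between the two ortho hydroxyls may be poor (benzylation next to the methyl group), or over-benzylation may occur.
Fallback, setting out from 9 and returning at 10: the differentiation is moved from alkylation to cleavage. Exhaustive benzylation (BnBr, K2CO3, DMF) gives 2,4,6-tris(benzyloxy)-3-methylbenzaldehyde F9. MgBr2·OEt2 should then remove one ortho benzyl group only, preferring the ether forced out of plane between formyl and methyl (more Lewis basic, strain relieved), which gives 10. The site of the free hydroxyl would be confirmed by NOE before going on.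

Further compounds
F1 | step 5 | methyl 2-(benzyloxy)-6-hydroxy-4-methoxybenzoate | COC(=O)c1c(O)cc(OC)cc1OCc1ccccc1
F2 | step 5 | methyl 6-(benzyloxy)-3-formyl-2-hydroxy-4-methoxybenzoate | COC(=O)c1c(O)c(C=O)c(OC)cc1OCc1ccccc1
F3 | step 5 | methyl 6-(benzyloxy)-2-hydroxy-4-methoxy-3-[(E)-3-oxo-3-phenylprop-1-en-1-yl]benzoate | COC(=O)c1c(O)c(/C=C/C(=O)c2ccccc2)c(OC)cc1OCc1ccccc1
F4 | step 5 | methyl 6-(benzyloxy)-2-hydroxy-4-methoxy-3-(3-oxo-3-phenylpropyl)benzoate | COC(=O)c1c(O)c(CCC(=O)c2ccccc2)c(OC)cc1OCc1ccccc1
F5 | step 5 | methyl 6-(benzyloxy)-2-hydroxy-3-[(R)-3-hydroxy-3-phenylpropyl]-4-methoxybenzoate | COC(=O)c1c(O)c(CC[C@@H](O)c2ccccc2)c(OC)cc1OCc1ccccc1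
F6 | step 12 | [(S)-7-(benzyloxy)-5-methoxy-2-phenylchroman-8-yl]methanol | COc1cc(OCc2ccccc2)c(CO)c2c1CC[C@@H](c1ccccc1)O2
F7 | step 12 | (S)-7-(benzyloxy)-5-methoxy-2-phenylchroman-8-carbaldehyde | COc1cc(OCc2ccccc2)c(C=O)c2c1CC[C@@H](c1ccccc1)O2
F8 | step 12 | 5-(benzyloxy)-2-{(E)-2-[(S)-7-(benzyloxy)-5-methoxy-2-phenylchroman-8-yl]ethenyl}-3-methoxy-4-methylphenol | COc1cc(OCc2ccccc2)c(/C=C/c2c(O)cc(OCc3ccccc3)c(C)c2OC)c2c1CC[C@@H](c1ccccc1)O2
F9 | step 7 | 2,4,6-tris(benzyloxy)-3-methylbenzaldehyde | Cc1c(OCc2ccccc2)cc(OCc2ccccc2)c(C=O)c1OCc1ccccc1
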